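## Plan

- **Enabling feature.** In the bicyclo[2.2.2]octane (bridgeheads C1 and C4; bridges C2–C3, C5=C6, C7–C8), C4 is β and C8 is α to the C7 ketone. The C8 hydroxyl lies anti to the C4–C5 bond across ring C1–C2–C3–C4–C8–C7. This is the imprint of backside opening of a C4–C8 epoxy ketone by C5 of a β-diketone arm on C1.
- **Cuts, in retrosynthetic order.** Tetronate O–CH3 and the sorbyl Cα=Cβ bond (aldol condensation with crotonaldehyde); C4–C5 (epoxide alkylation); C5–acyl (Claisen condensation with a hex-4-enoyl donor); the epoxide C–O bonds; tetronate C3′–C4′ (Dieckmann) and C3–C5′ (vinylogous Mukaiyama aldol with methyl pyruvate); C1–C6 and C1–CH3 (enolate aldol and methylation), arriving at (R)-carvone.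
- **Forward order.** The carvone ring becomes ring C1–C2–C3–C4–C8–C7. C1 is made quaternary, C3 is functionalised through the dienol ether, the tetronate ring is closed, the epoxide is installed, the diketone chain is completed at C5, the C5=C6 bridge closes the cage, and the sorbyl chain and the tetronate OH are unveiled last.
- **Stereochemistry.** C2 comes from (R)-carvone. The C1 acyl arm, the C3 substituent and the epoxide each enter anti to the vicinal substituent already present. C5′ is set by the Cu(OTf)2/(S,S)-tBu-box catalyst. C4 arises by inversion of the epoxide carbon and C8 is carried through unchanged.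

Key step: step 14

Remark: cage locants C1–C8 (tetronate O1′–C5′) are used for all ring intermediates, β is the face of ring C1–C2–C3–C4–C8–C7 that carries the C1 acyl arm and α the opposite face; (E)-hex-4-enoic acid is taken as purchasable; the carbinol centres in 7–9, 11–17 and 26 and the trioxolane centre in 2 are epimer mixtures that are erased later, and 5 is drawn as its major epimer.

## Route

Step 1
Reactants: 1 (R)-carvone
Product: 3 (5R)-5-acetyl-2-methylcyclohex-2-en-1-one, via secondary ozonide 2 (not isolated)
Conditions: O3 (1 equiv), CH2Cl2, −78 °C; then PPh3, −78 °C to rt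
Reagents that add atoms: ozone, [O-][O+]=O
Why: Ozonolysis with reductive work-up cleaves the electron-rich 1,1-disubstituted isopropenyl alkene far faster than the electron-poor conjugated ring alkene when ozone is limited to one equivalent, and the cold neutral conditions leave the C2 stereocentre (α to the new ketone) untouched.

Step 2
Reactants: 3 (5R)-5-acetyl-2-methylcyclohex-2-en-1-one
Product: 4 (5R)-2-methyl-5-(2-methyl-1,3-dioxolan-2-yl)cyclohex-2-en-1-one
Conditions: (TMSOCH2)2, TMSOTf (2 mol%), CH2Cl2, −78 °C; pyridine quench
Reagents that add atoms: 1,2-bis(trimethylsilyloxy)ethane, C[Si](C)(C)OCCO[Si](C)(C)C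
Why: TMSOTf-catalysed ketalisation with the bis-silyl ether of ethylene glycol is kinetically selective for the saturated methyl ketone over the less electrophilic conjugated enone carbonyl, and the aprotic conditions at −78 °C avoid enolisation of the C2–H that is α to a carbonyl at this stage, so the carvone-derived centre is kept.

Step 3
Reactants: 4 (5R)-2-methyl-5-(2-methyl-1,3-dioxolan-2-yl)cyclohex-2-en-1-one
Product: 5 (5R,6S)-2,6-dimethyl-5-(2-methyl-1,3-dioxolan-2-yl)cyclohex-2-en-1-one (trans, major epimer)
Conditions: LiN(iPr)2, THF, −78 °C; MeI, −78 to 0 °C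
Reagents that add atoms: iodomethane, CI
Why: Kinetic α′-deprotonation of the enone and SN2 methylation of the lithium enolate (enolate alkylation) introduce the C1 methyl group mainly trans to the C2 dioxolanyl substituent, a configuration that does not matter because C1 is planarised again in step 4.

Step 4
Reactants: 5 (5R,6S)-2,6-dimethyl-5-(2-methyl-1,3-dioxolan-2-yl)cyclohex-2-en-1-one; 6 acetaldehyde
Product: 8 (5R,6R)-6-[1-(tert-butyldimethylsilyloxy)ethyl]-2,6-dimethyl-5-(2-methyl-1,3-dioxolan-2-yl)cyclohex-2-en-1-one, via β-hydroxy ketone 7 (not isolated)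
Conditions: LiN(iPr)2, THF, −78 °C; CH3CHO, −78 °C; then TBSOTf, 2,6-lutidine, −78 to 0 °C
Reagents that add atoms: tert-butyldimethylsilyl triflate, CC(C)(C)[Si](C)(C)OS(=O)(=O)C(F)(F)F
Why: The remaining α′-proton at C1 is removed kinetically and the tetrasubstituted lithium enolate adds to acetaldehyde (aldol addition) on the β-face, anti to the vicinal α-dioxolanyl group at C2, which sets the C1 quaternary centre with the future acyl carbon C6 β and the methyl α, while in-flask O-silylation of the lithium aldolate blocks retro-aldol cleavage and protects the carbinol, whose own configuration is erased in step 11.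

Step 5
Reactants: 8 (5R,6R)-6-[1-(tert-butyldimethylsilyloxy)ethyl]-2,6-dimethyl-5-(2-methyl-1,3-dioxolan-2-yl)cyclohex-2-en-1-one
Product: 9 linear TMS dienol ether C7(OSiMe3)=C8(CH3)–C4H=C3H with 1α-CH3, 1β-[1-(TBSO)ethyl], 2α-(2-methyl-1,3-dioxolan-2-yl)
Conditions: LiN(iPr)2, THF, −78 °C; TMSCl, −78 to 0 °C; pentane, filtration
Reagents that add atoms: chlorotrimethylsilane, C[Si](C)(C)Cl
Why: With C1 quaternary the only protons the amide base can remove next to the enone are the γ-hydrogens at C3, so O-silylation of the extended enolate (silyl dienol ether formation) gives the linear 1-silyloxy-1,3-diene regiospecifically and without touching a stereocentre.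

Step 6
Reactants: 9 TMS dienol ether; 10 methyl pyruvate
Product: 12 γ-aldol adduct (enone C7(=O)–C8(CH3)=C4H; 3β-[(2S)-2-hydroxy-1-methoxy-1-oxopropan-2-yl]; 2α-dioxolanyl; 1α-CH3; 1β-[1-(TBSO)ethyl]), via O-TMS ether 11 (not isolated)
Conditions: Cu(OTf)2 (10 mol%), 2,2′-(propane-2,2-diyl)bis[(4S)-4-tert-butyl-4,5-dihydrooxazole] (11 mol%), THF, −78 to −40 °C; then citric acid, MeOH, 0 °C
Reagents that add atoms: none
Why: In this vinylogous Mukaiyama aldol addition the dienol ether attacks the copper-chelated pyruvate ketone through its γ-carbon C3, since attack at the methyl-bearing α-carbon C8 is hindered and would not restore the enone, on the β-face anti to the α-dioxolanyl group at C2, while the C2-symmetric bis(oxazoline) ligand shields one face of the bound pyruvate and is expected to give the (S)-configured tertiary carbinol C5′, the sense established for this catalyst with pyruvate esters; mild acid then removes the transferred trimethylsilyl group.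

Step 7
Reactants: 12 γ-aldol adduct
Product: 13 C5′ propionate of 12
Conditions: (EtCO)2O, DMAP, Et3N, CH2Cl2, 40 °C
Reagents that add atoms: propionic anhydride, CCC(=O)OC(=O)CC
Why: DMAP-catalysed O-acylation of the only free hydroxyl, the tertiary C5′ carbinol, installs the propionyl unit that will supply C2′, C3′ and the 3′-methyl group of the tetronate, and no stereocentre is involved.

Step 8
Reactants: 13 C5′ propionate
Product: 15 enone carrying the 3β-[(5′S)-4′-methoxy-3′,5′-dimethyl-2′-oxo-2′,5′-dihydrofuran-5′-yl] group (O-methyl tetronate), via tetronic acid 14 (not isolated)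
Conditions: KN(SiMe3)2 (2.1 equiv), THF, −78 to −20 °C; then Me2SO4, DMF, 0 °C to rt
Reagents that add atoms: dimethyl sulfate, COS(=O)(=O)OC
Why: Dieckmann condensation of the kinetically formed propionate enolate onto the geminal methyl ester is a fast 5-exo-trig closure that should outrun deprotonation of the hindered C3–H or conjugate addition to the congested enone, and O-methylation of the resulting tetronate salt at O4′ masks the acidic, nucleophilic enol for the later steps; C5′ is quaternary and cannot epimerise.

Step 9
Reactants: 15 O-methyl tetronate enone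
Product: 16 4α,8α-epoxy ketone (3β-tetronate, 2α-dioxolanyl, 1α-CH3, 1β-[1-(TBSO)ethyl])
Conditions: 30% H2O2, NaOH (aq), MeOH, 0 °C
Reagents that add atoms: hydrogen peroxide, OO
Why: In this Weitz–Scheffer epoxidation the hydroperoxide anion adds to the enone β-carbon C4 on the α-face, anti to the bulky β-tetronate on vicinal C3, and the enolate closes onto the peroxide oxygen on the same face, which fixes C8 in its final configuration and C4 in the configuration that the key step will invert; the tetronate alkene is a donor-substituted, tetrasubstituted enoate and is not attacked.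

Step 10
Reactants: 16 epoxy ketone silyl ether
Product: 17 epoxy ketone with free 1β-(1-hydroxyethyl) group
Conditions: HF·pyridine, pyridine, THF, 0 °C to rt
Reagents that add atoms: none
Why: Fluoride-mediated cleavage of the silyl ether with pyridine-buffered HF·pyridine frees the secondary alcohol without generating an alkoxide (no retro-aldol, no intramolecular epoxide opening) and leaves the dioxolane and the epoxide intact.

Step 11
Reactants: 17 epoxy hydroxy ketone
Product: 18 epoxy diketone with 1β-acetyl group (C6 carbonyl, C5 methyl)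
Conditions: Dess–Martin periodinane, pyridine, CH2Cl2, rt
Reagents that add atoms: none
Why: Dess–Martin oxidation under buffered conditions converts the secondary alcohol into the C1 acetyl group and thereby removes the carbinol epimer mixture, the non-enolisable C7/C6 diketone being stable in the absence of nucleophiles.

Step 12
Reactants: 19 (E)-hex-4-enoic acid
Product: 21 1-[(E)-hex-4-enoyl]-1H-benzotriazole, via acid chloride 20 (not isolated)
Conditions: (COCl)2, DMF (cat.), CH2Cl2, 0 °C to rt; concentrate; then 1H-benzotriazole, Et3N, CH2Cl2, 0 °C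
Reagents that add atoms: 1H-benzotriazole, c1ccc2[nH]nnc2c1
Why: Conversion of the acid into its chloride and N-acylation of benzotriazole give a crystalline neutral acyl donor known to C-acylate ketone enolates cleanly, and the isolated (E)-alkene is untouched.

Step 13
Reactants: 18 epoxy diketone; 21 1-[(E)-hex-4-enoyl]-1H-benzotriazole
Product: 22 epoxy ketone with the β-diketone arm C1–C6(=O)–C5H2–C(=O)–CH2CH2CH=CHCH3 (3β-O-methyl tetronate, 2α-dioxolanyl, 4α,8α-epoxide)
Conditions: LiN(SiMe3)2 (2.2 equiv), THF, −78 °C; 21, −78 °C; AcOH quench at −78 °C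
Reagents that add atoms: none
Why: In this crossed Claisen condensation the hindered amide base forms the kinetic lithium enolate of the only enolisable ketone, the C6 methyl ketone, which is C-acylated by the acylbenzotriazole, the second equivalent of base converting the product into its diketonate so that over-acylation is avoided, and at −78 °C neither enolate opens the epoxide.

Step 14
Reactants: 22 epoxy β-diketone
Product: 23 bicyclo[2.2.2]octene cage (C5 (E)-hex-4-enoyl, C6 enol, C7 ketone, C8 tertiary OH anti to C4–C5, C3 O-methyl tetronate, C2 dioxolanyl)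
Conditions: DBU (1.5 equiv), LiClO4 (2 equiv), THF, rt to 50 °C; pH 4 phosphate work-up
Reagents that add atoms: none
Why: DBU removes a C5 proton of the β-diketone, the only C–H acid in 22, and the carbon of the lithium-chelated diketonate attacks the LiClO4-activated epoxide at C4 from the β-face, anti to the breaking C4–O bond, so that C4 is inverted, the C4–C5 bond forms and the C8 oxygen leaves as a tertiary alkoxide that is at once protonated by the remaining, still acidic C5–H. The closest known reaction type is the intramolecular SN2 opening of an epoxide by a 1,3-dicarbonyl carbanion with trans-diaxial (Fürst–Plattner) geometry. One ring closes, the carbocycle C1–C6–C5–C4–C3–C2 (equally C1–C6–C5–C4–C8–C7) that completes the bicyclo[2.2.2]octane, in a 6-exo-tet mode through a boat of the cyclohexanone in which the β-oriented C1 acyl arm sits over C4. The one new stereocentre, C4, is controlled by the α-configuration of the epoxide set in step 9, because backside attack can only deliver C5 to the β-face, while C8 keeps its configuration and its hydroxyl ends up anti to C4–C5 as in the target. The step needs attack at C4 rather than C8 and C- rather than O-alkylation: C8 is quaternary and would demand a five-membered closure with an unattainable backside trajectory, and chelation of both diketone oxygens by lithium leaves the central carbon as the nucleophilic site. Because the product is an enolised acyl-dicarbonyl held as its salt the alkylation is not reversible, the ketal keeps C2–H non-acidic, and the O-methylated tetronate cannot compete as an oxygen nucleophile.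

Step 15
Reactants: 23 cage ketal
Product: 24 cage methyl ketone (C2 acetyl)
Conditions: 2 M HCl, THF, rt
Reagents that add atoms: water, O
Why: Acid-catalysed hydrolysis of the dioxolane (acetal hydrolysis) unmasks the C2 acetyl group under conditions that the enolised acyl-dione, the tertiary ketol and the O-methyl tetronate tolerate, and C2, now enolisable, already sits in the thermodynamically preferred arrangement trans to the C3 tetronate.

Step 16
Reactants: 24 cage methyl ketone; 25 (E)-crotonaldehyde
Product: 26 β-hydroxy ketone (C2–C(=O)–CH2–CH(OH)–CH=CH–CH3)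
Conditions: LiN(iPr)2 (3.2 equiv), THF, −78 °C; crotonaldehyde, −78 °C; AcOH quench
Reagents that add atoms: none
Why: After the enol and the tertiary hydroxyl have been converted into lithium salts, the third equivalent of base deprotonates the unhindered acetyl methyl group kinetically and this enolate adds in 1,2-fashion to crotonaldehyde (directed aldol addition), the new carbinol centre being removed in step 17.

Step 17
Reactants: 26 β-hydroxy ketone
Product: 27 O-methyl ether of the target (C2 (2E,4E)-hexa-2,4-dienoyl)
Conditions: TsOH·H2O (10 mol%), toluene, 40 °C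
Reagents that add atoms: none
Why: Acid-catalysed dehydration of the β-hydroxy ketone, eased by the allylic position of the hydroxyl, completes the aldol condensation and gives the conjugated dienone with the thermodynamically favoured (E,E) geometry without affecting any stereocentre.

Step 18
Reactants: 27 O-methyl ether of the target
Product: 28 CNP0539719.2
Conditions: LiCl, DMSO, 60 °C; dilute HCl work-up
Reagents that add atoms: none
Why: Chloride attacks the O-methyl group of the vinylogous carbonate in an SN2 dealkylation, releasing the tetronic acid as its lithium salt that is protonated on work-up, under near-neutral conditions that spare the dienone, the ketol and all stereocentres.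

## Compound list

1 | (R)-carvone, (5R)-2-methyl-5-(prop-1-en-2-yl)cyclohex-2-en-1-one | CC1=CC[C@H](CC1=O)C(C)=C | starting material
2 | secondary ozonide, (5R)-2-methyl-5-(3-methyl-1,2,4-trioxolan-3-yl)cyclohex-2-en-1-one (not isolated) | CC1=CC[C@H](CC1=O)C2(C)OCOO2 | intermediate
3 | (5R)-5-acetyl-2-methylcyclohex-2-en-1-one | CC1=CC[C@H](CC1=O)C(C)=O | intermediate
4 | (5R)-2-methyl-5-(2-methyl-1,3-dioxolan-2-yl)cyclohex-2-en-1-one | CC1=CC[C@H](CC1=O)C2(C)OCCO2 | intermediate
5 | (5R,6S)-2,6-dimethyl-5-(2-methyl-1,3-dioxolan-2-yl)cyclohex-2-en-1-one (major trans epimer; the 6R epimer converges in step 4) | CC1=CC[C@H]([C@H](C)C1=O)C2(C)OCCO2 | intermediate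
6 | acetaldehyde | CC=O | starting material
7 | (5R,6R)-6-(1-hydroxyethyl)-2,6-dimethyl-5-(2-methyl-1,3-dioxolan-2-yl)cyclohex-2-en-1-one, lithium alkoxide in the flask (not isolated) | CC1=CC[C@H]([C@](C)(C(C)O)C1=O)C2(C)OCCO2 | intermediate
8 | (5R,6R)-6-[1-(tert-butyldimethylsilyloxy)ethyl]-2,6-dimethyl-5-(2-methyl-1,3-dioxolan-2-yl)cyclohex-2-en-1-one | CC1=CC[C@H]([C@](C)(C(C)O[Si](C)(C)C(C)(C)C)C1=O)C2(C)OCCO2 | intermediate
9 | linear TMS dienol ether C7(OSiMe3)=C8(CH3)–C4H=C3H; 1α-CH3, 1β-[1-(TBSO)ethyl], 2α-(2-methyl-1,3-dioxolan-2-yl) | CC1=C(O[Si](C)(C)C)[C@@](C)(C(C)O[Si](C)(C)C(C)(C)C)[C@@H](C=C1)C2(C)OCCO2 | intermediate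
10 | methyl pyruvate | CC(=O)C(=O)OC | starting material
11 | O-TMS ether of 12 (not isolated) | CC1=C[C@H]([C@](C)(O[Si](C)(C)C)C(=O)OC)[C@H]([C@](C)(C(C)O[Si](C)(C)C(C)(C)C)C1=O)C2(C)OCCO2 | intermediate
12 | γ-aldol adduct: enone C7(=O)–C8(CH3)=C4H with 3β-[(2S)-2-hydroxy-1-methoxy-1-oxopropan-2-yl], 2α-dioxolanyl, 1α-CH3, 1β-[1-(TBSO)ethyl] | CC1=C[C@H]([C@](C)(O)C(=O)OC)[C@H]([C@](C)(C(C)O[Si](C)(C)C(C)(C)C)C1=O)C2(C)OCCO2 | intermediate
13 | C5′ propionate of 12 | CC1=C[C@H]([C@](C)(OC(=O)CC)C(=O)OC)[C@H]([C@](C)(C(C)O[Si](C)(C)C(C)(C)C)C1=O)C2(C)OCCO2 | intermediate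
14 | tetronic acid: enone with 3β-[(5′S)-4′-hydroxy-3′,5′-dimethyl-2′-oxo-2′,5′-dihydrofuran-5′-yl], potassium salt in the flask (not isolated) | CC1=C[C@H]([C@]3(C)OC(=O)C(C)=C3O)[C@H]([C@](C)(C(C)O[Si](C)(C)C(C)(C)C)C1=O)C2(C)OCCO2 | intermediate
15 | O-methyl tetronate enone: 3β-[(5′S)-4′-methoxy-3′,5′-dimethyl-2′-oxo-2′,5′-dihydrofuran-5′-yl], 2α-dioxolanyl, 1α-CH3, 1β-[1-(TBSO)ethyl] | CC1=C[C@H]([C@]3(C)OC(=O)C(C)=C3OC)[C@H]([C@](C)(C(C)O[Si](C)(C)C(C)(C)C)C1=O)C2(C)OCCO2 | intermediate
16 | 4α,8α-epoxy ketone of 15 | C[C@]12O[C@H]1[C@H]([C@]3(C)OC(=O)C(C)=C3OC)[C@H]([C@](C)(C(C)O[Si](C)(C)C(C)(C)C)C2=O)C4(C)OCCO4 | intermediate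
17 | 4α,8α-epoxy ketone with free 1β-(1-hydroxyethyl) group | C[C@]12O[C@H]1[C@H]([C@]3(C)OC(=O)C(C)=C3OC)[C@H]([C@](C)(C(C)O)C2=O)C4(C)OCCO4 | intermediate
18 | 4α,8α-epoxy ketone with 1β-acetyl group | C[C@]12O[C@H]1[C@H]([C@]3(C)OC(=O)C(C)=C3OC)[C@H]([C@](C)(C(C)=O)C2=O)C4(C)OCCO4 | intermediate
19 | (E)-hex-4-enoic acid | C/C=C/CCC(=O)O | starting material
20 | (E)-hex-4-enoyl chloride (not isolated) | C/C=C/CCC(Cl)=O | intermediate
21 | 1-[(E)-hex-4-enoyl]-1H-benzotriazole | C/C=C/CCC(=O)n1nnc2ccccc12 | intermediate
22 | key-step precursor: 4α,8α-epoxy ketone with 1β-[(E)-3-oxooct-6-enoyl] arm, 1α-CH3, 2α-dioxolanyl, 3β-O-methyl tetronate | C[C@]12O[C@H]1[C@H]([C@]3(C)OC(=O)C(C)=C3OC)[C@H]([C@](C)(C(=O)CC(=O)CC/C=C/C)C2=O)C4(C)OCCO4 | intermediate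
23 | key-step product: bicyclo[2.2.2]oct-5-ene cage; C1 CH3, C2 dioxolanyl (side of the C7–C8 bridge), C3 O-methyl tetronate (side of the enol bridge), C5 (E)-hex-4-enoyl, C6 enol OH, C7 ketone, C8 CH3 and OH (OH anti to C4–C5) | CC3(OCCO3)[C@@H]1[C@@H]([C@]2(C)OC(=O)C(C)=C2OC)[C@H]2C(C(=O)CC/C=C/C)=C(O)[C@]1(C)C(=O)[C@@]2(C)O | intermediate
24 | cage methyl ketone (C2 acetyl) | CC(=O)[C@@H]1[C@@H]([C@]2(C)OC(=O)C(C)=C2OC)[C@H]2C(C(=O)CC/C=C/C)=C(O)[C@]1(C)C(=O)[C@@]2(C)O | intermediate
25 | (E)-crotonaldehyde | C/C=C/C=O | starting material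
26 | cage β-hydroxy ketone, C2 (E)-3-hydroxyhex-4-enoyl | C/C=C/C(O)CC(=O)[C@@H]1[C@@H]([C@]2(C)OC(=O)C(C)=C2OC)[C@H]2C(C(=O)CC/C=C/C)=C(O)[C@]1(C)C(=O)[C@@]2(C)O | intermediate
27 | 4′-O-methyl ether of the target | C/C=C/C=C/C(=O)[C@@H]1[C@@H]([C@]2(C)OC(=O)C(C)=C2OC)[C@H]2C(C(=O)CC/C=C/C)=C(O)[C@]1(C)C(=O)[C@@]2(C)O | intermediate
28 | CNP0539719.2 | C/C=C/C=C/C(=O)[C@@H]1[C@@H]([C@]2(C)OC(=O)C(C)=C2O)[C@H]2C(C(=O)CC/C=C/C)=C(O)[C@]1(C)C(=O)[C@@]2(C)O | target

## Step count and weak points

Total step count: 18. Longest linear sequence: 17 steps (steps 1–11 and 13–18 from (R)-carvone); step 12 is a one-step side branch.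

**Step 6.** The hindered γ-carbon may add only sluggishly to a ketone electrophile, or the substrate and catalyst preferences may be mismatched, so that facial selectivity at the pyruvate carbonyl (C5′) or at C3 is poor. The fallback builds the quaternary centre by enolate alkylation instead of ketone addition. Starting from dienol ether 9, the vinylogous Mukaiyama aldol is run with the far more reactive ethyl glyoxylate (same copper catalyst) to give the secondary α-hydroxy ester F1. Propionylation gives the diester F2, and Dieckmann closure with O-methylation as in step 8 gives the 5′-unsubstituted O-methyl tetronate F3, whose C5′ configuration is immaterial. Deprotonation at C5′ (LiN(iPr)2, THF, −78 °C) and methylation with MeI then create C5′, the planar furanolate being approached from the face turned away from the C2 dioxolanyl group. The route is rejoined at 15.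

**Step 14.** The boat-like closure next to the C3 tetronate may be slow, so that O-alkylation of the diketonate or retro-Claisen loss of the acyl arm takes over. The fallback reverses the order of acylation and cyclisation while forming the same C4–C5 bond and ring. From methyl ketone 18, KN(SiMe3)2 in THF (0 °C to rt) generates the smaller, more reactive acetyl enolate, which opens the epoxide at C4 in the same 6-exo mode with inversion to give the bicyclic dione carbinol F4. Its dianion (LiN(iPr)2, tertiary alkoxide plus C5 enolate) is then C-acylated with acylbenzotriazole 21, which returns to 23.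

**Step 8.** The ester enolate may undergo intramolecular conjugate addition to C4, or the base may trigger γ-deprotonation and elimination across C3–C5′ instead of the Claisen closure. The fallback is a base-free construction of the butenolide from hydroxy ester 12. Ketenylidenetriphenylphosphorane (Ph3P=C=C=O) in hot toluene adds the tertiary hydroxyl, and the resulting ester ylide closes by intramolecular Wittig olefination of the methyl ester. This gives directly the 4′-methoxy butenolide F5, which lacks the 3′-methyl group. Bromination at C3′ with NBS gives the bromo tetronate F6, and Suzuki–Miyaura methylation (trimethylboroxine, Pd(PPh3)4, K2CO3, dioxane, 90 °C) rejoins the route at 15.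

## Further compounds

F1 | step 6 | ethyl glyoxylate γ-adduct: enone with 3β-[1-hydroxy-2-ethoxy-2-oxoethyl] (carbinol centre undefined), 2α-dioxolanyl, 1α-CH3, 1β-[1-(TBSO)ethyl] | CC1=C[C@H](C(O)C(=O)OCC)[C@H]([C@](C)(C(C)O[Si](C)(C)C(C)(C)C)C1=O)C2(C)OCCO2
F2 | step 6 | propionate of F1 | CC1=C[C@H](C(OC(=O)CC)C(=O)OCC)[C@H]([C@](C)(C(C)O[Si](C)(C)C(C)(C)C)C1=O)C2(C)OCCO2
F3 | step 6 | 5′-unsubstituted O-methyl tetronate: enone with 3β-[4′-methoxy-3′-methyl-2′-oxo-2′,5′-dihydrofuran-5′-yl] (C5′ undefined) | CC1=C[C@H](C3OC(=O)C(C)=C3OC)[C@H]([C@](C)(C(C)O[Si](C)(C)C(C)(C)C)C1=O)C2(C)OCCO2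
F4 | step 14 | bicyclo[2.2.2]octane-dione carbinol: cage of 23 with C5H2 and C6 ketone, no acyl group on C5 | CC3(OCCO3)[C@@H]1[C@@H]([C@]2(C)OC(=O)C(C)=C2OC)[C@H]2CC(=O)[C@]1(C)C(=O)[C@@]2(C)O
F5 | step 8 | 3′-unsubstituted O-methyl tetronate: enone with 3β-[(5′S)-4′-methoxy-5′-methyl-2′-oxo-2′,5′-dihydrofuran-5′-yl] | CC1=C[C@H]([C@]3(C)OC(=O)C=C3OC)[C@H]([C@](C)(C(C)O[Si](C)(C)C(C)(C)C)C1=O)C2(C)OCCO2
F6 | step 8 | 3′-bromo O-methyl tetronate derived from F5 | CC1=C[C@H]([C@]3(C)OC(=O)C(Br)=C3OC)[C@H]([C@](C)(C(C)O[Si](C)(C)C(C)(C)C)C1=O)C2(C)OCCO2
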